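The C3–C4 bond of the pyranone ring (ring C) is the disconnection: the C4 ketone and the C3 carbinol form an acyloin, so both carbons can start as aldehydes. In one operation a chiral triazolylidene turns the ring-A aldehyde into an acyl-anion equivalent, closes ring C onto the side-chain aldehyde and fixes C2 and C3. This is possible because C2 is an epimerisable α-aryl-α-aryloxy aldehyde carbon in the open chain. The precursor is the tetra-O-benzyl dialdehyde 15, a 2-formylaryl ether of a 2-arylglycolaldehyde that already carries the (R)-1-arylethyl group at the future C6. Hydrogenolysis of all four benzyl ethers then releases the target.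

Key step: step 10

Assumption: the sense of induction of the iridium catalyst (step 3) and of the triazolium salt (step 10) cannot be predicted with certainty for these substrates, so the catalyst antipode that gives the required configuration is taken in each case; compounds 1, 3 and 11 are taken as commercial.

Step 1
Reactants: 1 3,5-bis(benzyloxy)phenol
Product: 2 [3,5-bis(benzyloxy)phenoxy]tri(propan-2-yl)silane
Conditions: TIPSCl, imidazole, DMF, rt
Reagents that add atoms: chlorotri(propan-2-yl)silane (TIPSCl), CC(C)[Si](Cl)(C(C)C)C(C)C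
Why: Silylation of the only free phenol gives a bulky silyl ether that is inert to n-BuLi, does not direct lithiation and shields C2/C6, so the next step is steered to C4.

Step 2
Reactants: 2 [3,5-bis(benzyloxy)phenoxy]tri(propan-2-yl)silane; 3 4'-(benzyloxy)acetophenone
Product: 6 {3,5-bis(benzyloxy)-4-[1-(4-(benzyloxy)phenyl)ethenyl]phenoxy}tri(propan-2-yl)silane, via aryllithium 4 (not isolated), via tertiary carbinol 5 (not isolated)
Conditions: n-BuLi, THF, 0 °C; then 3, −78 °C → rt; water quench; crude carbinol, p-TsOH·H2O (cat.), toluene, rt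
Reagents that add atoms: none
Why: Directed ortho-lithiation at the ring carbon flanked by two alkoxy groups, 1,2-addition of the aryllithium to the ketone and acid-catalysed E1 dehydration of the doubly benzylic tertiary carbinol should give the 1,1-diarylethene, which has no stereocentre.

Step 3
Reactants: 6 {3,5-bis(benzyloxy)-4-[1-(4-(benzyloxy)phenyl)ethenyl]phenoxy}tri(propan-2-yl)silane
Product: 7 {3,5-bis(benzyloxy)-4-[(1R)-1-(4-(benzyloxy)phenyl)ethyl]phenoxy}tri(propan-2-yl)silane
Conditions: [Ir(cod)(L*)]BArF (L* = chiral phosphine–oxazoline, 1–2 mol %), H2 (1–5 bar), CH2Cl2, rt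
Reagents that add atoms: none
Why: Iridium-catalysed asymmetric hydrogenation of a 1,1-diarylethene: the di-ortho-alkoxy ring is twisted out of the alkene plane while the 4-benzyloxyphenyl ring stays coplanar, so the chiral pocket can tell the two faces apart and set the (R)-benzylic centre, and benzyl and silyl ethers are inert to the homogeneous catalyst.

Step 4
Reactants: 7 {3,5-bis(benzyloxy)-4-[(1R)-1-(4-(benzyloxy)phenyl)ethyl]phenoxy}tri(propan-2-yl)silane
Product: 8 3,5-bis(benzyloxy)-4-[(1R)-1-(4-(benzyloxy)phenyl)ethyl]phenol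
Conditions: TBAF, THF, 0 °C
Reagents that add atoms: none
Why: Fluoride-induced cleavage of the aryl silyl ether (desilylation) leaves the benzyl ethers and the non-acidic diarylmethine centre untouched.

Step 5
Reactants: 8 3,5-bis(benzyloxy)-4-[(1R)-1-(4-(benzyloxy)phenyl)ethyl]phenol
Product: 10 4,6-bis(benzyloxy)-5-[(1R)-1-(4-(benzyloxy)phenyl)ethyl]-2-hydroxybenzaldehyde, via salicyl alcohol 9 (not isolated)
Conditions: MgCl2, Et3N, (CH2O)n, MeCN, reflux
Reagents that add atoms: formaldehyde (as paraformaldehyde), C=O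
Why: Magnesium-mediated ortho-formylation of a phenol (Casnati–Skattebøl reaction): the magnesium phenoxide delivers formaldehyde to the ortho carbon and a second formaldehyde oxidises the salicyl alcohol by hydride transfer, and since the two ortho positions of 8 are equivalent only one regioisomer can form.

Step 6
Reactants: 11 methyl [4-(benzyloxy)phenyl]acetate
Product: 12 methyl 2-bromo-2-[4-(benzyloxy)phenyl]acetate (racemic)
Conditions: NBS, AIBN (cat.), PhCF3, 80 °C
Reagents that add atoms: N-bromosuccinimide, O=C1CCC(=O)N1Br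
Why: Wohl–Ziegler radical bromination at the C–H that is both benzylic and α to the ester, which should react faster than the O-benzyl methylene; the racemic centre is harmless because this carbon (later C2) is equilibrated in step 10.

Step 7
Reactants: 10 4,6-bis(benzyloxy)-5-[(1R)-1-(4-(benzyloxy)phenyl)ethyl]-2-hydroxybenzaldehyde; 12 methyl 2-bromo-2-[4-(benzyloxy)phenyl]acetate
Product: 13 methyl 2-[4-(benzyloxy)phenyl]-2-{3,5-bis(benzyloxy)-4-[(1R)-1-(4-(benzyloxy)phenyl)ethyl]-2-formylphenoxy}acetate (both epimers at the acetate carbon)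
Conditions: K2CO3, DMF, rt
Reagents that add atoms: none
Why: Williamson ether synthesis in which the phenoxide displaces bromide from the activated α-bromo arylacetate at room temperature, mild enough to avoid aldol closure of the ester carbon onto the aldehyde; the new centre forms as both epimers.

Step 8
Reactants: 13 methyl 2-[4-(benzyloxy)phenyl]-2-{3,5-bis(benzyloxy)-4-[(1R)-1-(4-(benzyloxy)phenyl)ethyl]-2-formylphenoxy}acetate
Product: 14 2-[4-(benzyloxy)phenyl]-2-{3,5-bis(benzyloxy)-4-[(1R)-1-(4-(benzyloxy)phenyl)ethyl]-2-(hydroxymethyl)phenoxy}ethan-1-ol (both epimers)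
Conditions: LiAlH4, THF, 0 °C; aq. NaOH work-up
Reagents that add atoms: none
Why: Hydride reduction takes the ester and the aryl aldehyde to the diol together, so the two carbonyl groups need not be told apart; the work-up is kept basic because the trialkoxybenzyl alcohol ionises easily in acid.

Step 9
Reactants: 14 2-[4-(benzyloxy)phenyl]-2-{3,5-bis(benzyloxy)-4-[(1R)-1-(4-(benzyloxy)phenyl)ethyl]-2-(hydroxymethyl)phenoxy}ethan-1-ol
Product: 15 2-[4-(benzyloxy)phenyl]-2-{3,5-bis(benzyloxy)-4-[(1R)-1-(4-(benzyloxy)phenyl)ethyl]-2-formylphenoxy}acetaldehyde (both C2 epimers)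
Conditions: Dess–Martin periodinane, pyridine, CH2Cl2, 0 °C → rt; used crude
Reagents that add atoms: none
Why: Double Dess–Martin oxidation of both primary alcohols under pyridine buffering should give the dialdehyde without over-oxidation; the epimer mixture at C2 is intended and the sensitive α-aryloxy aldehyde is carried on at once.

Step 10
Reactants: 15 2-[4-(benzyloxy)phenyl]-2-{3,5-bis(benzyloxy)-4-[(1R)-1-(4-(benzyloxy)phenyl)ethyl]-2-formylphenoxy}acetaldehyde
Product: 16 (2R,3R)-5,7-bis(benzyloxy)-2-[4-(benzyloxy)phenyl]-6-[(1R)-1-(4-(benzyloxy)phenyl)ethyl]-3-hydroxy-2,3-dihydro-4H-chromen-4-one (tetra-O-benzyl ether of the target, 3-OH free)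
Conditions: chiral aminoindanol-derived N-C6F5 triazolium tetrafluoroborate (20 mol %), i-Pr2NEt, toluene (0.02 M), 0 °C → rt
Reagents that add atoms: none
Why: Proposed new method: the triazolylidene adds to the ring-A aldehyde, proton transfer gives the hydroxy-enamine, and this acyl-anion equivalent attacks the side-chain aldehyde carbon to form C3–C4 in a 6-exo-trig closure of the pyranone ring before the carbene leaves from the C4 alkoxide. The closest known reactions are carbene-catalysed intramolecular aldehyde–ketone crossed benzoin cyclisations of 2-(2-oxoalkoxy)benzaldehydes to 3-hydroxychroman-4-ones and aldehyde–aldehyde benzoin ring closures; an aldehyde acceptor with an epimerisable α-aryl-α-aryloxy carbon has not been used this way. C2 is set by dynamic kinetic resolution: the amine base interconverts the two C2 epimers of 15 through the enol, and the chiral carbene lets one of them cyclise faster. C3 is set in the bond-forming event by the aldehyde face that the catalyst-bound enaminol reaches anti to the C2 aryl group, and the resulting 2,3-trans (diequatorial) acyloin is also the more stable one should C3 equilibrate through the enediol. The step needs the ring-A aldehyde to be the acyl donor; this is supported by the crowded α-branched surroundings of the side-chain aldehyde and by the more acidic benzylic carbene adduct. The wrong 3-keto-4-hydroxy regioisomer has an unconjugated ketone that can revert by retro-benzoin, whereas the C4 ketone of 16 is conjugated to the trioxygenated ring A and should resist carbene re-addition.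

Step 11
Reactants: 16 (2R,3R)-5,7-bis(benzyloxy)-2-[4-(benzyloxy)phenyl]-6-[(1R)-1-(4-(benzyloxy)phenyl)ethyl]-3-hydroxy-2,3-dihydro-4H-chromen-4-one
Product: 17 (2R,3R)-3,5,7-trihydroxy-2-(4-hydroxyphenyl)-6-[(1R)-1-(4-hydroxyphenyl)ethyl]-2,3-dihydro-4H-chromen-4-one
Conditions: H2 (1 atm), 10% Pd/C, EtOAc–MeOH, rt
Reagents that add atoms: none
Why: Catalytic hydrogenolysis of the four aryl benzyl ethers under neutral conditions, as is routine for benzylated dihydroflavonols, leaves C2, C3 and the diarylmethine centre untouched, and the reaction is stopped once the benzyl groups are gone to spare the benzylic C2–O1 bond.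

Compound list
1 | 3,5-bis(benzyloxy)phenol | Oc1cc(OCc2ccccc2)cc(OCc2ccccc2)c1 | starting material
2 | [3,5-bis(benzyloxy)phenoxy]tri(propan-2-yl)silane | CC(C)[Si](Oc1cc(OCc2ccccc2)cc(OCc2ccccc2)c1)(C(C)C)C(C)C | intermediate
3 | 4'-(benzyloxy)acetophenone | CC(=O)c1ccc(OCc2ccccc2)cc1 | starting material
4 | [2,6-bis(benzyloxy)-4-(triisopropylsilyloxy)phenyl]lithium (not isolated) | [Li]c1c(OCc2ccccc2)cc(O[Si](C(C)C)(C(C)C)C(C)C)cc1OCc1ccccc1 | intermediate
5 | 1-[2,6-bis(benzyloxy)-4-(triisopropylsilyloxy)phenyl]-1-[4-(benzyloxy)phenyl]ethan-1-ol, racemic (not isolated) | CC(O)(c1ccc(OCc2ccccc2)cc1)c1c(OCc2ccccc2)cc(O[Si](C(C)C)(C(C)C)C(C)C)cc1OCc1ccccc1 | intermediate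
6 | {3,5-bis(benzyloxy)-4-[1-(4-(benzyloxy)phenyl)ethenyl]phenoxy}tri(propan-2-yl)silane | C=C(c1ccc(OCc2ccccc2)cc1)c1c(OCc2ccccc2)cc(O[Si](C(C)C)(C(C)C)C(C)C)cc1OCc1ccccc1 | intermediate
7 | {3,5-bis(benzyloxy)-4-[(1R)-1-(4-(benzyloxy)phenyl)ethyl]phenoxy}tri(propan-2-yl)silane | C[C@H](c1ccc(OCc2ccccc2)cc1)c1c(OCc2ccccc2)cc(O[Si](C(C)C)(C(C)C)C(C)C)cc1OCc1ccccc1 | intermediate
8 | 3,5-bis(benzyloxy)-4-[(1R)-1-(4-(benzyloxy)phenyl)ethyl]phenol | C[C@H](c1ccc(OCc2ccccc2)cc1)c1c(OCc2ccccc2)cc(O)cc1OCc1ccccc1 | intermediate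
9 | 3,5-bis(benzyloxy)-4-[(1R)-1-(4-(benzyloxy)phenyl)ethyl]-2-(hydroxymethyl)phenol (not isolated) | C[C@H](c1ccc(OCc2ccccc2)cc1)c1c(OCc2ccccc2)cc(O)c(CO)c1OCc1ccccc1 | intermediate
10 | 4,6-bis(benzyloxy)-5-[(1R)-1-(4-(benzyloxy)phenyl)ethyl]-2-hydroxybenzaldehyde | C[C@H](c1ccc(OCc2ccccc2)cc1)c1c(OCc2ccccc2)cc(O)c(C=O)c1OCc1ccccc1 | intermediate
11 | methyl [4-(benzyloxy)phenyl]acetate | COC(=O)Cc1ccc(OCc2ccccc2)cc1 | starting material
12 | methyl 2-bromo-2-[4-(benzyloxy)phenyl]acetate (racemic) | COC(=O)C(Br)c1ccc(OCc2ccccc2)cc1 | intermediate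
13 | methyl 2-[4-(benzyloxy)phenyl]-2-{3,5-bis(benzyloxy)-4-[(1R)-1-(4-(benzyloxy)phenyl)ethyl]-2-formylphenoxy}acetate (epimers at the acetate carbon) | C[C@H](c1ccc(OCc2ccccc2)cc1)c1c(OCc2ccccc2)cc(OC(C(=O)OC)c2ccc(OCc3ccccc3)cc2)c(C=O)c1OCc1ccccc1 | intermediate
14 | 2-[4-(benzyloxy)phenyl]-2-{3,5-bis(benzyloxy)-4-[(1R)-1-(4-(benzyloxy)phenyl)ethyl]-2-(hydroxymethyl)phenoxy}ethan-1-ol (epimers) | C[C@H](c1ccc(OCc2ccccc2)cc1)c1c(OCc2ccccc2)cc(OC(CO)c2ccc(OCc3ccccc3)cc2)c(CO)c1OCc1ccccc1 | intermediate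
15 | 2-[4-(benzyloxy)phenyl]-2-{3,5-bis(benzyloxy)-4-[(1R)-1-(4-(benzyloxy)phenyl)ethyl]-2-formylphenoxy}acetaldehyde (C2 epimers) | C[C@H](c1ccc(OCc2ccccc2)cc1)c1c(OCc2ccccc2)cc(OC(C=O)c2ccc(OCc3ccccc3)cc2)c(C=O)c1OCc1ccccc1 | intermediate
16 | (2R,3R)-5,7-bis(benzyloxy)-2-[4-(benzyloxy)phenyl]-6-[(1R)-1-(4-(benzyloxy)phenyl)ethyl]-3-hydroxy-2,3-dihydro-4H-chromen-4-one | C[C@H](c1ccc(OCc2ccccc2)cc1)c1c(OCc2ccccc2)cc2c(c1OCc1ccccc1)C(=O)[C@H](O)[C@@H](c1ccc(OCc3ccccc3)cc1)O2 | intermediate
17 | (2R,3R)-3,5,7-trihydroxy-2-(4-hydroxyphenyl)-6-[(1R)-1-(4-hydroxyphenyl)ethyl]-2,3-dihydro-4H-chromen-4-one | C[C@H](c1ccc(O)cc1)c1c(O)cc2c(c1O)C(=O)[C@H](O)[C@@H](c1ccc(O)cc1)O2 | target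

Total steps: 11. Longest linear sequence: 10 steps (steps 1–5 and 7–11).

Steps most likely to fail

1. Step 10 (Proposed new method).
- The carbene may add to the side-chain aldehyde instead; the resulting enaminol can expel the ring-A phenoxide (internal redox to an arylacetyl azolium), which cleaves the C2–O1 bond irreversibly.
- Adduct formation at the crowded, electron-rich ring-A aldehyde may be too slow.
- C2 selectivity may erode if epimerisation is slower than ring closure or if the closure becomes reversible.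
- The base may drive aldol closure of the C2 enol onto the ring-A aldehyde.

Fallback with known chemistry, setting out from salicylaldehyde 10 and rejoining the route at 16: excess methylmagnesium bromide should add to 10 to give the 2-(1-hydroxyethyl)phenol F1, and manganese dioxide should oxidise its benzylic carbinol to the 2'-hydroxyacetophenone F2. The phenol is protected as the methoxymethyl ether F3 (MOMCl, NaH), and Claisen–Schmidt condensation with 4-(benzyloxy)benzaldehyde (KOH, EtOH) should give the (E)-chalcone F4. Juliá–Colonna epoxidation (poly-L-leucine, urea–hydrogen peroxide, DBU, THF) should give the (αR,βS)-epoxide F5. Methanolic HCl then removes the methoxymethyl group, and the freed phenol opens the epoxide at the benzylic carbon with inversion, which should give the 2,3-trans (2R,3R) dihydroflavonol 16.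

2. Step 3.
- Facial discrimination by the catalyst may be insufficient.
- The acidic iridium hydride may trigger cationic dimerisation of the electron-rich alkene.

Fallback setting out from alkene 6 and rejoining at phenol 8: hydrogenation with an achiral neutral catalyst (RhCl(PPh3)3, H2) should give the racemic diarylethane F6, and TBAF should give the racemic phenol F7. Preparative chromatography on a chiral stationary phase then separates 8 from its (S)-enantiomer F8, which is set aside.

3. Step 2.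
- n-BuLi may deprotonate an O-benzyl methylene instead of the ring (followed by [1,2]-Wittig rearrangement).
- The hindered aryllithium may enolise ketone 3 instead of adding to it.

Fallback setting out from phenol 1 and rejoining at carbinol 5: Vilsmeier–Haack formylation (POCl3, DMF) para to the hydroxyl should give 2,6-bis(benzyloxy)-4-hydroxybenzaldehyde F9, to be separated from the minor ortho isomer. Silylation (TIPSCl, imidazole) gives the silyl ether F10, and commercial 4-(benzyloxy)phenylmagnesium bromide adds to give the diarylmethanol F11. Manganese dioxide gives the benzophenone F12, which cannot enolise, and methylmagnesium bromide then gives carbinol 5, which is dehydrated to 6 as in step 2.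

Further compounds
F1 | step 10 | 3,5-bis(benzyloxy)-4-[(1R)-1-(4-(benzyloxy)phenyl)ethyl]-2-(1-hydroxyethyl)phenol (carbinol epimers) | C[C@H](c1ccc(OCc2ccccc2)cc1)c1c(OCc2ccccc2)cc(O)c(C(C)O)c1OCc1ccccc1
F2 | step 10 | 1-{4,6-bis(benzyloxy)-5-[(1R)-1-(4-(benzyloxy)phenyl)ethyl]-2-hydroxyphenyl}ethan-1-one | C[C@H](c1ccc(OCc2ccccc2)cc1)c1c(OCc2ccccc2)cc(O)c(C(C)=O)c1OCc1ccccc1
F3 | step 10 | 1-{4,6-bis(benzyloxy)-5-[(1R)-1-(4-(benzyloxy)phenyl)ethyl]-2-(methoxymethoxy)phenyl}ethan-1-one | C[C@H](c1ccc(OCc2ccccc2)cc1)c1c(OCc2ccccc2)cc(OCOC)c(C(C)=O)c1OCc1ccccc1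
F4 | step 10 | (E)-1-{4,6-bis(benzyloxy)-5-[(1R)-1-(4-(benzyloxy)phenyl)ethyl]-2-(methoxymethoxy)phenyl}-3-[4-(benzyloxy)phenyl]prop-2-en-1-one | C[C@H](c1ccc(OCc2ccccc2)cc1)c1c(OCc2ccccc2)cc(OCOC)c(C(=O)/C=C/c2ccc(OCc3ccccc3)cc2)c1OCc1ccccc1
F5 | step 10 | {4,6-bis(benzyloxy)-5-[(1R)-1-(4-(benzyloxy)phenyl)ethyl]-2-(methoxymethoxy)phenyl}{(2R,3S)-3-[4-(benzyloxy)phenyl]oxiran-2-yl}methanone | C[C@H](c1ccc(OCc2ccccc2)cc1)c1c(OCc2ccccc2)cc(OCOC)c(C(=O)[C@@H]2O[C@H]2c2ccc(OCc3ccccc3)cc2)c1OCc1ccccc1
F6 | step 3 | racemic {3,5-bis(benzyloxy)-4-[1-(4-(benzyloxy)phenyl)ethyl]phenoxy}tri(propan-2-yl)silane | CC(c1ccc(OCc2ccccc2)cc1)c1c(OCc2ccccc2)cc(O[Si](C(C)C)(C(C)C)C(C)C)cc1OCc1ccccc1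
F7 | step 3 | racemic 3,5-bis(benzyloxy)-4-[1-(4-(benzyloxy)phenyl)ethyl]phenol | CC(c1ccc(OCc2ccccc2)cc1)c1c(OCc2ccccc2)cc(O)cc1OCc1ccccc1
F8 | step 3 | 3,5-bis(benzyloxy)-4-[(1S)-1-(4-(benzyloxy)phenyl)ethyl]phenol | C[C@@H](c1ccc(OCc2ccccc2)cc1)c1c(OCc2ccccc2)cc(O)cc1OCc1ccccc1
F9 | step 2 | 2,6-bis(benzyloxy)-4-hydroxybenzaldehyde | O=Cc1c(OCc2ccccc2)cc(O)cc1OCc1ccccc1
F10 | step 2 | 2,6-bis(benzyloxy)-4-(triisopropylsilyloxy)benzaldehyde | O=Cc1c(OCc2ccccc2)cc(O[Si](C(C)C)(C(C)C)C(C)C)cc1OCc1ccccc1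
F11 | step 2 | [2,6-bis(benzyloxy)-4-(triisopropylsilyloxy)phenyl][4-(benzyloxy)phenyl]methanol (racemic) | OC(c1ccc(OCc2ccccc2)cc1)c1c(OCc2ccccc2)cc(O[Si](C(C)C)(C(C)C)C(C)C)cc1OCc1ccccc1
F12 | step 2 | [2,6-bis(benzyloxy)-4-(triisopropylsilyloxy)phenyl][4-(benzyloxy)phenyl]methanone | O=C(c1ccc(OCc2ccccc2)cc1)c1c(OCc2ccccc2)cc(O[Si](C(C)C)(C(C)C)C(C)C)cc1OCc1ccccc1
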